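**Retrosynthetic overview**

1. The target is reached from its 5,7-bis(triisopropylsilyl) ether by fluoride cleavage, and the prenyl group from an allyl group by cross-metathesis, so only two neutral steps follow the ring construction.
2. Key disconnection: the dihydropyranone ring O1–C2–C3–C4–C4a–C8a is cut at C2–C3 and at C4–C4a into an aryl vinyl ether (used as its HCl adduct, the source of the aryl oxocarbenium ion C4a=C8a–O1=C2) and methylketene (C3=C4=O); their formal [4+2] union closes the ring and sets C2 and C3.
3. Enabling feature: C2 sits on O1 at the aldehyde oxidation level, C3–C4(=O) is a propanoyl (methylketene) unit, and C4a is the only unsubstituted carbon of the phloroglucinol ring, ortho to O1 and to the C5 oxygen and para to the C7 oxygen.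
4. The aryl vinyl ether goes back to a 4-propyl-dihydrocoumarin whose lactone ring is a temporary ring that keeps the future O1 apart from the other two phenol oxygens: Pechmann coumarin from phloroglucinol, silylation of 7-OH, allylation of 5-OH, CuH asymmetric conjugate reduction (hexanoate center), Claisen shift of allyl to C6, silylation, methanolysis, O-vinylation (coumarin numbering).
5. Order of rings: benzene ring (bought), lactone ring (made in step 1, opened in step 7), dihydropyranone ring (step 10).

Key step: step 10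

Assumption: for steps 4 and 10 the sense of induction of the chiral ligand and of the chiral squaramide is taken to be the one stated; if a test run shows the opposite sense, the mirror-image ligand or catalyst is used.

TIPS = triisopropylsilyl (iPr3Si).

**Route**

Step 1
Reactants: 1 phloroglucinol (benzene-1,3,5-triol); 2 ethyl 3-oxohexanoate
Product: 3 5,7-dihydroxy-4-propyl-2H-chromen-2-one
Conditions: conc. H2SO4, 0 °C → rt
Reagents that add atoms: none
Why: Pechmann condensation (acid-promoted transesterification, ring C-alkylation by the ketone and dehydration), which on the threefold-symmetric triphenol can give only one coumarin.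

Step 2
Reactants: 3 5,7-dihydroxy-4-propyl-2H-chromen-2-one
Product: 4 5-hydroxy-4-propyl-7-[(triisopropylsilyl)oxy]-2H-chromen-2-one
Conditions: iPr3SiCl (1.05 equiv), imidazole, DMF, 0 °C
Reagents that add atoms: triisopropylsilyl chloride, CC(C)[Si](Cl)(C(C)C)C(C)C
Why: Selective monosilylation, in which the bulky silyl chloride should take the more acidic and unhindered 7-OH because 5-OH is shielded by the peri propyl group on C4.

Step 3
Reactants: 4 5-hydroxy-4-propyl-7-[(triisopropylsilyl)oxy]-2H-chromen-2-one
Product: 5 5-(allyloxy)-4-propyl-7-[(triisopropylsilyl)oxy]-2H-chromen-2-one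
Conditions: allyl bromide, K2CO3, dry acetone, reflux
Reagents that add atoms: allyl bromide, C=CCBr
Why: Williamson ether synthesis on the remaining phenoxide, which places the allyl group on the oxygen whose only free ortho position is C6.

Step 4
Reactants: 5 5-(allyloxy)-4-propyl-7-[(triisopropylsilyl)oxy]-2H-chromen-2-one
Product: 6 (4R)-5-(allyloxy)-4-propyl-7-[(triisopropylsilyl)oxy]chroman-2-one
Conditions: Cu(OAc)2·H2O (5 mol%), (S)-DTBM-SEGPHOS (5 mol%), (EtO)2MeSiH (1.3 equiv), t-BuOH (1.3 equiv), toluene, 0 °C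
Reagents that add atoms: none
Why: Copper hydride-catalysed asymmetric conjugate (1,4-) reduction of a coumarin, in which the bisphosphine-bound CuH adds hydride to one face of C4 (ligand control sets the R center) and tert-butanol protonates the copper enolate so that the lactone is not reduced further.

Step 5
Reactants: 6 (4R)-5-(allyloxy)-4-propyl-7-[(triisopropylsilyl)oxy]chroman-2-one
Product: 7 (4R)-6-allyl-5-hydroxy-4-propyl-7-[(triisopropylsilyl)oxy]chroman-2-one
Conditions: PhNEt2, 190 °C
Reagents that add atoms: none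
Why: Aromatic Claisen ([3,3]-sigmatropic) rearrangement, which should deliver the allyl group to C6 because the other ortho position (C4a) is substituted, and which leaves the C4 center untouched.

Step 6
Reactants: 7 (4R)-6-allyl-5-hydroxy-4-propyl-7-[(triisopropylsilyl)oxy]chroman-2-one
Product: 8 (4R)-6-allyl-4-propyl-5,7-bis[(triisopropylsilyl)oxy]chroman-2-one
Conditions: iPr3SiOTf, 2,6-lutidine, CH2Cl2, 0 °C → rt
Reagents that add atoms: triisopropylsilyl trifluoromethanesulfonate, CC(C)[Si](OS(=O)(=O)C(F)(F)F)(C(C)C)C(C)C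
Why: Silylation of a hindered phenol with a silyl triflate and a hindered base, done while the lactone ring still ties back the neighbouring side chain.

Step 7
Reactants: 8 (4R)-6-allyl-4-propyl-5,7-bis[(triisopropylsilyl)oxy]chroman-2-one
Product: 9 methyl (3R)-3-{3-allyl-6-hydroxy-2,4-bis[(triisopropylsilyl)oxy]phenyl}hexanoate
Conditions: NaOMe (1.1 equiv), MeOH–THF, −40 °C; AcOH
Reagents that add atoms: sodium methoxide, C[O-].[Na+]
Why: Methanolysis (transesterification) of an aryl lactone by methoxide, fast at low temperature and driven by phenoxide formation, which frees exactly the oxygen that the temporary lactone ring had kept apart from the two silylated ones.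

Step 8
Reactants: 9 methyl (3R)-3-{3-allyl-6-hydroxy-2,4-bis[(triisopropylsilyl)oxy]phenyl}hexanoate
Product: 10 methyl (3R)-3-{3-allyl-2,4-bis[(triisopropylsilyl)oxy]-6-(vinyloxy)phenyl}hexanoate
Conditions: Cu(OAc)2 (1 equiv), 2,4,6-trivinylcyclotriboroxane·pyridine (0.7 equiv), pyridine, CH2Cl2, air, rt
Reagents that add atoms: 2,4,6-trivinylcyclotriboroxane–pyridine complex, C=CB1OB(C=C)OB(C=C)O1.c1ccncc1
Why: Chan–Lam-type copper-mediated O-vinylation of a phenol with a vinylboroxine at room temperature, mild enough that the hydroxy ester should not close back to the lactone.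

Step 9
Reactants: 11 propionic anhydride
Product: 12 methylketene (prop-1-en-1-one), kept as a cold toluene solution
Conditions: flash vacuum pyrolysis, 550 °C; condensed into toluene, −78 °C
Reagents that add atoms: none
Why: Thermal cracking of a carboxylic anhydride to a ketene and the acid, the standard gas-phase route to low-molecular-weight ketenes.

Step 10
Reactants: 10 methyl (3R)-3-{3-allyl-2,4-bis[(triisopropylsilyl)oxy]-6-(vinyloxy)phenyl}hexanoate; 12 methylketene
Product: 16 methyl (3R)-3-{(2R,3S)-6-allyl-2,3-dimethyl-4-oxo-5,7-bis[(triisopropylsilyl)oxy]chroman-8-yl}hexanoate, via α-chloro ether 13 (not isolated), via acyl chloride 14 (not isolated), via acyl triflate 15 (not isolated)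
Conditions: HCl (1.0 equiv, Et2O), toluene, −78 °C; then 12 (3 equiv), chiral chloride-binding squaramide (10 mol%), −78 → −40 °C; excess 12 removed in vacuo; then 2,6-di-tert-butylpyridine, AgOTf, −78 → −30 °C
Reagents that add atoms: none
Why: Proposed new method: HCl turns the vinyl ether into α-chloro ether 13, the squaramide binds its chloride to give a chiral (E)-aryl oxocarbenium chloride ion pair, the nucleophilic α-carbon of methylketene 12 adds to it and chloride returns to the acyl cation to give acyl chloride 14, and AgOTf then makes mixed anhydride 15, which acylates the arene, so that overall the 2-oxadiene C4a=C8a–O1=C2 and the ketene C3=C4 bond are joined in a formal [4+2] union. The closest known reactions are the Lewis acid-promoted addition of ketenes to α-halo ethers (β-alkoxy acyl chlorides), hydrogen-bond-donor (anion-binding) catalysed enantioselective additions of π-nucleophiles to oxocarbenium ions made from α-chloro ethers, the oxa-Povarov reaction of aryl oxocarbenium ions with alkenes and the Friedel–Crafts cyclisation of 3-aryloxypropanoyl chlorides to chroman-4-ones. The dihydropyranone ring closes by 6-exo-dig attack of C4a on the acyl cation (intramolecular Friedel–Crafts acylation) and rearomatises by loss of a proton to the hindered pyridine, which is too encumbered to deprotonate the acyl cation at C3. C2 (R) is set by the catalyst: the squaramide-bound chloride covers the Re face of the oxocarbenium carbon, so the ketene adds to the Si face, and both epimers of 13 converge on the same ion pair. C3 (S) is set in the same bond formation by an open antiperiplanar approach with the ketene hydrogen between the aryloxy and methyl groups of C2 (Re face of the ketene carbon), the arrangement that makes acetal–enol silane additions syn selective, and the syn adduct is the cis ring. The step needs regioselective acylation and a clean cation–nucleophile pairing: the substrate secures the first because C4a is the only unsubstituted ring carbon and lies ortho to O1 and to the C5 silyloxy group and para to the C7 silyloxy group, and the second because all vinyl ether is stored as chloride 13 before the ketene is added, the phenols are silylated and the terminal allyl group is a far weaker nucleophile than a prenyl group.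

Step 11
Reactants: 16 methyl (3R)-3-{(2R,3S)-6-allyl-2,3-dimethyl-4-oxo-5,7-bis[(triisopropylsilyl)oxy]chroman-8-yl}hexanoate
Product: 17 methyl (3R)-3-{(2R,3S)-2,3-dimethyl-6-(3-methylbut-2-en-1-yl)-4-oxo-5,7-bis[(triisopropylsilyl)oxy]chroman-8-yl}hexanoate
Conditions: 2-methyl-2-butene (excess), second-generation Grubbs catalyst RuCl2(=CHPh)(H2IMes)(PCy3) (5 mol%), CH2Cl2, 40 °C
Reagents that add atoms: 2-methyl-2-butene, CC=C(C)C
Why: Olefin cross-metathesis of a terminal allyl group with excess 2-methyl-2-butene, a standard allyl-to-prenyl conversion under neutral conditions that should not touch the epimerisable C3 center.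

Step 12
Reactants: 17 methyl (3R)-3-{(2R,3S)-2,3-dimethyl-6-(3-methylbut-2-en-1-yl)-4-oxo-5,7-bis[(triisopropylsilyl)oxy]chroman-8-yl}hexanoate
Product: 18 methyl (3R)-3-[(2R,3S)-5,7-dihydroxy-2,3-dimethyl-6-(3-methylbut-2-en-1-yl)-4-oxochroman-8-yl]hexanoate (CNP0068017.1)
Conditions: Bu4NF (3 equiv), AcOH (3 equiv), THF, 0 °C
Reagents that add atoms: none
Why: Fluoride-mediated cleavage of aryl silyl ethers, buffered with acetic acid so that no free phenoxide is present to epimerise C3 or to lactonise onto the ester.

**Compound list**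

1 | phloroglucinol (benzene-1,3,5-triol) | Oc1cc(O)cc(O)c1 | starting material
2 | ethyl 3-oxohexanoate | CCCC(=O)CC(=O)OCC | starting material
3 | 5,7-dihydroxy-4-propyl-2H-chromen-2-one | CCCC1=CC(=O)Oc2cc(O)cc(O)c12 | intermediate
4 | 5-hydroxy-4-propyl-7-[(triisopropylsilyl)oxy]-2H-chromen-2-one | CCCC1=CC(=O)Oc2cc(O[Si](C(C)C)(C(C)C)C(C)C)cc(O)c12 | intermediate
5 | 5-(allyloxy)-4-propyl-7-[(triisopropylsilyl)oxy]-2H-chromen-2-one | CCCC1=CC(=O)Oc2cc(O[Si](C(C)C)(C(C)C)C(C)C)cc(OCC=C)c12 | intermediate
6 | (4R)-5-(allyloxy)-4-propyl-7-[(triisopropylsilyl)oxy]chroman-2-one | CCC[C@@H]1CC(=O)Oc2cc(O[Si](C(C)C)(C(C)C)C(C)C)cc(OCC=C)c12 | intermediate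
7 | (4R)-6-allyl-5-hydroxy-4-propyl-7-[(triisopropylsilyl)oxy]chroman-2-one | CCC[C@@H]1CC(=O)Oc2cc(O[Si](C(C)C)(C(C)C)C(C)C)c(CC=C)c(O)c12 | intermediate
8 | (4R)-6-allyl-4-propyl-5,7-bis[(triisopropylsilyl)oxy]chroman-2-one | CCC[C@@H]1CC(=O)Oc2cc(O[Si](C(C)C)(C(C)C)C(C)C)c(CC=C)c(O[Si](C(C)C)(C(C)C)C(C)C)c12 | intermediate
9 | methyl (3R)-3-{3-allyl-6-hydroxy-2,4-bis[(triisopropylsilyl)oxy]phenyl}hexanoate | CCC[C@H](CC(=O)OC)c1c(O)cc(O[Si](C(C)C)(C(C)C)C(C)C)c(CC=C)c1O[Si](C(C)C)(C(C)C)C(C)C | intermediate
10 | methyl (3R)-3-{3-allyl-2,4-bis[(triisopropylsilyl)oxy]-6-(vinyloxy)phenyl}hexanoate | CCC[C@H](CC(=O)OC)c1c(OC=C)cc(O[Si](C(C)C)(C(C)C)C(C)C)c(CC=C)c1O[Si](C(C)C)(C(C)C)C(C)C | intermediate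
11 | propionic anhydride | CCC(=O)OC(=O)CC | starting material
12 | methylketene (prop-1-en-1-one) | CC=C=O | intermediate
13 | methyl (3R)-3-{3-allyl-6-(1-chloroethoxy)-2,4-bis[(triisopropylsilyl)oxy]phenyl}hexanoate (both configurations at the chloro carbon; not isolated) | CCC[C@H](CC(=O)OC)c1c(OC(C)Cl)cc(O[Si](C(C)C)(C(C)C)C(C)C)c(CC=C)c1O[Si](C(C)C)(C(C)C)C(C)C | intermediate
14 | (2S,3R)-3-{4-allyl-2-[(3R)-1-methoxy-1-oxohexan-3-yl]-3,5-bis[(triisopropylsilyl)oxy]phenoxy}-2-methylbutanoyl chloride (not isolated) | CCC[C@H](CC(=O)OC)c1c(O[C@H](C)[C@H](C)C(=O)Cl)cc(O[Si](C(C)C)(C(C)C)C(C)C)c(CC=C)c1O[Si](C(C)C)(C(C)C)C(C)C | intermediate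
15 | (2S,3R)-3-{4-allyl-2-[(3R)-1-methoxy-1-oxohexan-3-yl]-3,5-bis[(triisopropylsilyl)oxy]phenoxy}-2-methylbutanoyl trifluoromethanesulfonate (mixed anhydride; not isolated) | CCC[C@H](CC(=O)OC)c1c(O[C@H](C)[C@H](C)C(=O)OS(=O)(=O)C(F)(F)F)cc(O[Si](C(C)C)(C(C)C)C(C)C)c(CC=C)c1O[Si](C(C)C)(C(C)C)C(C)C | intermediate
16 | methyl (3R)-3-{(2R,3S)-6-allyl-2,3-dimethyl-4-oxo-5,7-bis[(triisopropylsilyl)oxy]chroman-8-yl}hexanoate | CCC[C@H](CC(=O)OC)c1c(O[Si](C(C)C)(C(C)C)C(C)C)c(CC=C)c(O[Si](C(C)C)(C(C)C)C(C)C)c2c1O[C@H](C)[C@H](C)C2=O | intermediate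
17 | methyl (3R)-3-{(2R,3S)-2,3-dimethyl-6-(3-methylbut-2-en-1-yl)-4-oxo-5,7-bis[(triisopropylsilyl)oxy]chroman-8-yl}hexanoate | CCC[C@H](CC(=O)OC)c1c(O[Si](C(C)C)(C(C)C)C(C)C)c(CC=C(C)C)c(O[Si](C(C)C)(C(C)C)C(C)C)c2c1O[C@H](C)[C@H](C)C2=O | intermediate
18 | methyl (3R)-3-[(2R,3S)-5,7-dihydroxy-2,3-dimethyl-6-(3-methylbut-2-en-1-yl)-4-oxochroman-8-yl]hexanoate | CCC[C@H](CC(=O)OC)c1c(O)c(CC=C(C)C)c(O)c2c1O[C@H](C)[C@H](C)C2=O | target

**Step count and risks**

Total: 12 steps. Longest linear sequence: 11 steps (steps 1–8 and 10–12, from phloroglucinol); step 9 is a one-step side branch.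

Steps most likely to fail:

1. Step 10 (proposed new method). The ketene may add too slowly to the hydrogen-bonded ion pair, so that ketene oligomerisation or uncatalysed ionisation takes over. Facial selectivity at C2 may be poor. Cis control at C3 may be lost, either through a closed instead of an open approach or through reversible loss of the α-proton at the acyl cation stage. Fallback (known chemistry; the O1–C2 bond is made by Mitsunobu inversion and both centers come from the chiral pool): it sets out from phenol 9 and comes back to the route at acyl chloride 14. Commercial tert-butyl (S)-3-hydroxybutanoate is methylated through its dianion (LiN(iPr)2, MeI; Fráter–Seebach alkylation, anti selective) to tert-butyl (2S,3S)-3-hydroxy-2-methylbutanoate F1. Mitsunobu etherification of 9 with F1 (PPh3, diisopropyl azodicarboxylate, toluene, 0 °C → rt) should give, with inversion at the carbinol carbon, tert-butyl (2S,3R)-3-{4-allyl-2-[(3R)-1-methoxy-1-oxohexan-3-yl]-3,5-bis[(triisopropylsilyl)oxy]phenoxy}-2-methylbutanoate F2. The tert-butyl ester is cleaved with Me3SiOTf and 2,6-lutidine (CH2Cl2, 0 °C, then aqueous work-up) to the corresponding (2S,3R)-carboxylic acid F3. 1-Chloro-N,N,2-trimethylprop-1-en-1-amine (CH2Cl2, 0 °C) converts F3 into 14 under neutral conditions, and 14 is closed with AgOTf and 2,6-di-tert-butylpyridine as in the last stage of step 10 to give 16.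

2. Step 4. Hydride delivery to the peri-hindered β-carbon may be slow, the aryl lactone may be reduced further to the lactol, or face selectivity may be insufficient. Fallback (resolution instead of asymmetric catalysis): it sets out from coumarin 5 and comes back at lactone 6. Conjugate reduction with [(Ph3P)CuH]6 (toluene, rt) gives racemic 5-(allyloxy)-4-propyl-7-[(triisopropylsilyl)oxy]chroman-2-one F4. Aminolysis with (S)-1-phenylethylamine (toluene, 60 °C) opens it to two diastereomeric hydroxy amides, from which (3R)-3-{2-(allyloxy)-6-hydroxy-4-[(triisopropylsilyl)oxy]phenyl}-N-[(1S)-1-phenylethyl]hexanamide F5 is separated by chromatography or crystallisation. Heating F5 with p-TsOH in toluene closes the lactone again with loss of the amine and gives 6.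

3. Step 8. Coupling of the ortho-substituted phenol may be slow, so that relactonisation of the hydroxy ester back to 8 wins. Fallback (alkylation and elimination instead of copper coupling): it sets out from phenol 9 and comes back at vinyl ether 10. Alkylation of 9 with excess 1,2-dibromoethane (Cs2CO3, DMF, rt) gives methyl (3R)-3-{3-allyl-6-(2-bromoethoxy)-2,4-bis[(triisopropylsilyl)oxy]phenyl}hexanoate F6. Displacement of bromide by PhSeNa (from PhSeSePh and NaBH4, EtOH, 0 °C) gives methyl (3R)-3-{3-allyl-6-[2-(phenylselanyl)ethoxy]-2,4-bis[(triisopropylsilyl)oxy]phenyl}hexanoate F7. Oxidation with H2O2 (NaHCO3, THF, 0 °C → rt) and selenoxide syn-elimination gives 10.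

Further compounds
F1 | step 10 | tert-butyl (2S,3S)-3-hydroxy-2-methylbutanoate | C[C@H](O)[C@H](C)C(=O)OC(C)(C)C
F2 | step 10 | tert-butyl (2S,3R)-3-{4-allyl-2-[(3R)-1-methoxy-1-oxohexan-3-yl]-3,5-bis[(triisopropylsilyl)oxy]phenoxy}-2-methylbutanoate | CCC[C@H](CC(=O)OC)c1c(O[C@H](C)[C@H](C)C(=O)OC(C)(C)C)cc(O[Si](C(C)C)(C(C)C)C(C)C)c(CC=C)c1O[Si](C(C)C)(C(C)C)C(C)C
F3 | step 10 | (2S,3R)-3-{4-allyl-2-[(3R)-1-methoxy-1-oxohexan-3-yl]-3,5-bis[(triisopropylsilyl)oxy]phenoxy}-2-methylbutanoic acid | CCC[C@H](CC(=O)OC)c1c(O[C@H](C)[C@H](C)C(=O)O)cc(O[Si](C(C)C)(C(C)C)C(C)C)c(CC=C)c1O[Si](C(C)C)(C(C)C)C(C)C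
F4 | step 4 | racemic 5-(allyloxy)-4-propyl-7-[(triisopropylsilyl)oxy]chroman-2-one | CCCC1CC(=O)Oc2cc(O[Si](C(C)C)(C(C)C)C(C)C)cc(OCC=C)c12
F5 | step 4 | (3R)-3-{2-(allyloxy)-6-hydroxy-4-[(triisopropylsilyl)oxy]phenyl}-N-[(1S)-1-phenylethyl]hexanamide | CCC[C@H](CC(=O)N[C@@H](C)c1ccccc1)c1c(O)cc(O[Si](C(C)C)(C(C)C)C(C)C)cc1OCC=C
F6 | step 8 | methyl (3R)-3-{3-allyl-6-(2-bromoethoxy)-2,4-bis[(triisopropylsilyl)oxy]phenyl}hexanoate | CCC[C@H](CC(=O)OC)c1c(OCCBr)cc(O[Si](C(C)C)(C(C)C)C(C)C)c(CC=C)c1O[Si](C(C)C)(C(C)C)C(C)C
F7 | step 8 | methyl (3R)-3-{3-allyl-6-[2-(phenylselanyl)ethoxy]-2,4-bis[(triisopropylsilyl)oxy]phenyl}hexanoate | CCC[C@H](CC(=O)OC)c1c(OCC[Se]c2ccccc2)cc(O[Si](C(C)C)(C(C)C)C(C)C)c(CC=C)c1O[Si](C(C)C)(C(C)C)C(C)C
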